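**Strategy**

The plan rests on cutting the unactivated C4–C5 methylene–methylene bond of the tridecyl chain, which lies homoallylic to the C2 acetoxy stereocentre. Since neither carbon carries a polarity handle, both are brought in as alkene termini of like polarity and united by Ru-catalysed cross-metathesis between homoallylic diacetate 17 (C4 as =CH2) and 1-decene. Compound 17 comes from an aryl Grignard reagent and (R)-2-allyloxirane, which fixes C2. The transient C4=C5 olefin is erased by the same hydrogenation that removes the benzyl ether on the C5′ phenol of the benzene ring, so the final step unveils the free hydroxyl beside two acetates. The 1′,2′,3′,5′ arene pattern derives from 5-bromovanillin.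

Key step: step 9

Remark on numbering and stereochemistry: C1–C13 are the chain carbons counted from the benzylic carbon; 1′–6′ are the ring carbons (1′ chain, 2′ OAc, 3′ OMe, 5′ OH). The target is the (R)-enantiomer. The cross-metathesis should give mainly the E olefin 19; any Z isomer (compound F5 of the further compounds) is carried along and converges in step 10.

**Route**

Step 1
Reactants: 1 5-bromovanillin; 2 chloromethyl methyl ether
Product: 3 3-bromo-5-methoxy-4-(methoxymethoxy)benzaldehyde
Conditions: MOMCl, i-Pr2NEt, CH2Cl2, 0 °C → rt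
Reagents that add atoms: chloromethyl methyl ether, COCCl
Why: O-alkylation of the acidic phenol with the reactive α-chloro ether (Williamson-type MOM protection) should proceed cleanly and leaves the aldehyde untouched.

Step 2
Reactants: 3 3-bromo-5-methoxy-4-(methoxymethoxy)benzaldehyde; 4 meta-chloroperbenzoic acid
Product: 6 3-bromo-5-methoxy-4-(methoxymethoxy)phenol, via aryl formate 5 (not isolated)
Conditions: mCPBA, NaHCO3, CH2Cl2, 0 °C → rt; then K2CO3 (cat.), MeOH, rt
Reagents that add atoms: meta-chloroperbenzoic acid, OOC(=O)c1cccc(Cl)c1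
Why: Baeyer–Villiger (Dakin-type) oxidation, in which the para-alkoxy aryl group should migrate in preference to hydride; the formate is then methanolysed while the buffered medium spares the MOM ether.

Step 3
Reactants: 6 3-bromo-5-methoxy-4-(methoxymethoxy)phenol; 7 benzyl bromide
Product: 8 5-(benzyloxy)-1-bromo-3-methoxy-2-(methoxymethoxy)benzene
Conditions: BnBr, K2CO3, DMF, rt
Reagents that add atoms: benzyl bromide, BrCc1ccccc1
Why: Williamson ether synthesis on the unhindered phenoxide installs the group that masks the future free 5′-OH until the last step.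

Step 4
Reactants: 9 (R)-epichlorohydrin; 10 vinylmagnesium bromide
Product: 11 (2R)-1-chloropent-4-en-2-ol
Conditions: vinylMgBr, CuI (10 mol%), THF, −40 → −20 °C; aq NH4Cl
Reagents that add atoms: vinylmagnesium bromide, C=C[Mg]Br
Why: Copper-catalysed Grignard opening of the epoxide at its unsubstituted ring carbon is much faster than displacement of the primary chloride, and the stereocentre is not attacked, so it keeps its configuration (R by CIP).

Step 5
Reactants: 11 (2R)-1-chloropent-4-en-2-ol
Product: 12 (2R)-2-(prop-2-en-1-yl)oxirane [(R)-2-allyloxirane]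
Conditions: NaOH (powdered), Et2O, rt; distillation
Reagents that add atoms: none
Why: Intramolecular Williamson (halohydrin) closure, in which the alkoxide displaces chloride at the primary carbon; the C–O bond at the stereocentre is not broken, so the R configuration is retained.

Step 6
Reactants: 8 5-(benzyloxy)-1-bromo-3-methoxy-2-(methoxymethoxy)benzene; 12 (2R)-2-(prop-2-en-1-yl)oxirane
Product: 14 (2R)-1-[5-(benzyloxy)-3-methoxy-2-(methoxymethoxy)phenyl]pent-4-en-2-ol, via arylmagnesium bromide 13 (not isolated)
Conditions: Mg, LiCl, THF, rt; then CuI (10 mol%), 12, −30 → 0 °C; aq NH4Cl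
Reagents that add atoms: none
Why: Copper-catalysed aryl Grignard opening of a terminal epoxide (SN2 at the CH2 terminus) forms the aryl–C1 bond and carries the C2 configuration of 12 unchanged into the (R)-carbinol.

Step 7
Reactants: 14 (2R)-1-[5-(benzyloxy)-3-methoxy-2-(methoxymethoxy)phenyl]pent-4-en-2-ol
Product: 15 4-(benzyloxy)-2-[(2R)-2-hydroxypent-4-en-1-yl]-6-methoxyphenol
Conditions: conc. HCl (cat.), MeOH, 40 °C
Reagents that add atoms: none
Why: Acid-catalysed acetal exchange with methanol should cleave the phenolic MOM ether selectively, leaving the benzyl ether, the alkene and the carbinol stereocentre untouched.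

Step 8
Reactants: 15 4-(benzyloxy)-2-[(2R)-2-hydroxypent-4-en-1-yl]-6-methoxyphenol; 16 acetic anhydride
Product: 17 (2R)-1-[2-(acetyloxy)-5-(benzyloxy)-3-methoxyphenyl]pent-4-en-2-yl acetate
Conditions: Ac2O, pyridine, DMAP (cat.), CH2Cl2, rt
Reagents that add atoms: acetic anhydride, CC(=O)OC(C)=O
Why: DMAP-catalysed acylation should esterify both the hindered phenol and the secondary alcohol in one operation, without touching the stereocentre.

Step 9
Reactants: 17 (2R)-1-[2-(acetyloxy)-5-(benzyloxy)-3-methoxyphenyl]pent-4-en-2-yl acetate; 18 1-decene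
Product: 19 (2R,4E)-1-[2-(acetyloxy)-5-(benzyloxy)-3-methoxyphenyl]tridec-4-en-2-yl acetate
Conditions: 1-decene (4 equiv), Grubbs II (5 mol%), 1,4-benzoquinone (10 mol%), CH2Cl2, 40 °C
Reagents that add atoms: 1-decene, C=CCCCCCCCC
Why: Olefin cross-metathesis (Chauvin mechanism): the Ru alkylidene engages the terminal alkenes of 17 and 1-decene through ruthenacyclobutanes by successive [2+2]/retro-[2+2] events, and loss of ethene drives formation of the C4=C5 bond. The closest known reaction type is the cross-metathesis of two Type I terminal olefins, a homoallylic ester with an α-olefin. No ring is closed and no stereocentre is created; C2, two atoms away, is not touched, and the E/Z ratio is irrelevant because both isomers are hydrogenated in step 10. The selectivity needed is cross- over homo-coupling: the excess of cheap 1-decene and the reversibility of metathesis (homodimer of 17 re-enters the cycle) should channel 17 into 19, and the non-polar decene homodimer is removed by chromatography. Benzoquinone should suppress Ru–H double-bond migration that would blur the chain length, and the two acetates and the benzyl ether are inert to the catalyst.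

Step 10
Reactants: 19 (2R,4E)-1-[2-(acetyloxy)-5-(benzyloxy)-3-methoxyphenyl]tridec-4-en-2-yl acetate
Product: 20 (2R)-1-[2-(acetyloxy)-5-hydroxy-3-methoxyphenyl]tridecan-2-yl acetate
Conditions: H2 (1 atm), 10% Pd/C, EtOAc, rt
Reagents that add atoms: none
Why: Heterogeneous hydrogenation should saturate the C4=C5 olefin of either geometry and hydrogenolyse the aryl benzyl ether in the same operation, while both acetates and the C2 stereocentre are inert in the aprotic solvent.

**Compound list**

1 | 5-bromovanillin (3-bromo-4-hydroxy-5-methoxybenzaldehyde) | O=Cc1cc(Br)c(O)c(OC)c1 | starting material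
2 | chloromethyl methyl ether | COCCl | starting material
3 | 3-bromo-5-methoxy-4-(methoxymethoxy)benzaldehyde | O=Cc1cc(Br)c(OCOC)c(OC)c1 | intermediate
4 | meta-chloroperbenzoic acid | OOC(=O)c1cccc(Cl)c1 | starting material
5 | 3-bromo-5-methoxy-4-(methoxymethoxy)phenyl formate | O=COc1cc(Br)c(OCOC)c(OC)c1 | intermediate (not isolated)
6 | 3-bromo-5-methoxy-4-(methoxymethoxy)phenol | Oc1cc(Br)c(OCOC)c(OC)c1 | intermediate
7 | benzyl bromide | BrCc1ccccc1 | starting material
8 | 5-(benzyloxy)-1-bromo-3-methoxy-2-(methoxymethoxy)benzene | COCOc1c(Br)cc(OCc2ccccc2)cc1OC | intermediate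
9 | (R)-epichlorohydrin | ClC[C@H]1CO1 | starting material
10 | vinylmagnesium bromide | C=C[Mg]Br | starting material
11 | (2R)-1-chloropent-4-en-2-ol | ClC[C@H](O)CC=C | intermediate
12 | (2R)-2-(prop-2-en-1-yl)oxirane | C=CC[C@@H]1CO1 | intermediate
13 | [5-(benzyloxy)-3-methoxy-2-(methoxymethoxy)phenyl]magnesium bromide | COCOc1c([Mg]Br)cc(OCc2ccccc2)cc1OC | intermediate (not isolated)
14 | (2R)-1-[5-(benzyloxy)-3-methoxy-2-(methoxymethoxy)phenyl]pent-4-en-2-ol | C=CC[C@H](Cc1cc(OCc2ccccc2)cc(OC)c1OCOC)O | intermediate
15 | 4-(benzyloxy)-2-[(2R)-2-hydroxypent-4-en-1-yl]-6-methoxyphenol | C=CC[C@H](Cc1cc(OCc2ccccc2)cc(OC)c1O)O | intermediate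
16 | acetic anhydride | CC(=O)OC(C)=O | starting material
17 | (2R)-1-[2-(acetyloxy)-5-(benzyloxy)-3-methoxyphenyl]pent-4-en-2-yl acetate | C=CC[C@H](Cc1cc(OCc2ccccc2)cc(OC)c1OC(C)=O)OC(C)=O | intermediate
18 | 1-decene | C=CCCCCCCCC | starting material
19 | (2R,4E)-1-[2-(acetyloxy)-5-(benzyloxy)-3-methoxyphenyl]tridec-4-en-2-yl acetate | CCCCCCCC/C=C/C[C@H](Cc1cc(OCc2ccccc2)cc(OC)c1OC(C)=O)OC(C)=O | intermediate
20 | (2R)-1-[2-(acetyloxy)-5-hydroxy-3-methoxyphenyl]tridecan-2-yl acetate | CCCCCCCCCCC[C@H](Cc1cc(O)cc(OC)c1OC(C)=O)OC(C)=O | target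

**Step count**

Total steps: 10. Longest linear sequence: 8 (steps 1, 2, 3, 6, 7, 8, 9, 10 from 5-bromovanillin); steps 4 and 5 form the two-step epoxide branch.

**Steps most likely to fail**

1. Step 9 (cross-metathesis). What may go wrong: statistical homodimerisation of both partners, Ru-hydride-mediated double-bond migration that scrambles the chain length, or stalling through chelation of an acetate carbonyl to ruthenium. The fallback forms the same C4=C5 bond by Wittig olefination and sets out from 14. The alcohol is silylated (TBSCl, imidazole, DMF) to the tert-butyldimethylsilyl ether F1. Lemieux–Johnson cleavage (OsO4 cat., NaIO4, 2,6-lutidine, dioxane–H2O) gives the β-silyloxy aldehyde F2. The ylide from nonyltriphenylphosphonium bromide (CCCCCCCCC[P+](c1ccccc1)(c1ccccc1)c1ccccc1.[Br-]) and NaHMDS (THF, −78 °C → rt) converts it into the Z olefin F3. HCl in MeOH removes the silyl and MOM groups together to give the diol F4, and Ac2O/pyridine/DMAP gives the diacetate F5, the 4Z isomer of 19. F5 is hydrogenated under the conditions of step 10, so the fallback comes back to the route at 20.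

2. Step 6 (Grignard formation and epoxide opening). What may go wrong: slow or incomplete magnesium insertion into the electron-rich, ortho-substituted bromide, Wurtz-type biaryl formation, or halide opening of the volatile epoxide competing with aryl transfer. The fallback sets out from 8 and bypasses 12 by reversing the order of the two epoxide openings. Bromine–lithium exchange (n-BuLi, THF, −78 °C) and BF3·OEt2-promoted opening of (S)-epichlorohydrin (ClC[C@@H]1CO1) at the ring CH2 should give the chlorohydrin F6. K2CO3 in MeOH closes it to the arylmethyl oxirane F7. Vinylmagnesium bromide 10 with catalytic CuI (THF, −30 °C) opens F7 at its terminal carbon to give 14, where the route is rejoined.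

3. Step 7 (MOM cleavage). What may go wrong: the methoxymethyl cation released in acid is captured by the free homoallylic alcohol (mixed or cyclic formal, Prins-type cyclisation onto the alkene) instead of by methanol. The fallback sets out from 14 and blocks the carbinol before the acid step. Acetylation (Ac2O, pyridine, DMAP) gives the acetate F8. Aqueous HCl in THF (rt) then cleaves the MOM ether to the phenol F9. A second acetylation (Ac2O, pyridine, DMAP) gives 17, where the route is rejoined.

**Further compounds**

F1 | step 9 | tert-butyl{[(2R)-1-[5-(benzyloxy)-3-methoxy-2-(methoxymethoxy)phenyl]pent-4-en-2-yl]oxy}dimethylsilane | C=CC[C@H](Cc1cc(OCc2ccccc2)cc(OC)c1OCOC)O[Si](C)(C)C(C)(C)C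
F2 | step 9 | (3S)-4-[5-(benzyloxy)-3-methoxy-2-(methoxymethoxy)phenyl]-3-[(tert-butyldimethylsilyl)oxy]butanal | O=CC[C@H](Cc1cc(OCc2ccccc2)cc(OC)c1OCOC)O[Si](C)(C)C(C)(C)C
F3 | step 9 | tert-butyl{[(2R,4Z)-1-[5-(benzyloxy)-3-methoxy-2-(methoxymethoxy)phenyl]tridec-4-en-2-yl]oxy}dimethylsilane | CCCCCCCC/C=C\C[C@H](Cc1cc(OCc2ccccc2)cc(OC)c1OCOC)O[Si](C)(C)C(C)(C)C
F4 | step 9 | 4-(benzyloxy)-2-[(2R,4Z)-2-hydroxytridec-4-en-1-yl]-6-methoxyphenol | CCCCCCCC/C=C\C[C@H](Cc1cc(OCc2ccccc2)cc(OC)c1O)O
F5 | step 9 | (2R,4Z)-1-[2-(acetyloxy)-5-(benzyloxy)-3-methoxyphenyl]tridec-4-en-2-yl acetate | CCCCCCCC/C=C\C[C@H](Cc1cc(OCc2ccccc2)cc(OC)c1OC(C)=O)OC(C)=O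
F6 | step 6 | (2S)-1-[5-(benzyloxy)-3-methoxy-2-(methoxymethoxy)phenyl]-3-chloropropan-2-ol | ClC[C@@H](O)Cc1cc(OCc2ccccc2)cc(OC)c1OCOC
F7 | step 6 | (2S)-2-{[5-(benzyloxy)-3-methoxy-2-(methoxymethoxy)phenyl]methyl}oxirane | COCOc1c(C[C@H]2CO2)cc(OCc3ccccc3)cc1OC
F8 | step 7 | (2R)-1-[5-(benzyloxy)-3-methoxy-2-(methoxymethoxy)phenyl]pent-4-en-2-yl acetate | C=CC[C@H](Cc1cc(OCc2ccccc2)cc(OC)c1OCOC)OC(C)=O
F9 | step 7 | (2R)-1-[5-(benzyloxy)-2-hydroxy-3-methoxyphenyl]pent-4-en-2-yl acetate | C=CC[C@H](Cc1cc(OCc2ccccc2)cc(OC)c1O)OC(C)=O
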